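**Strategy**

The benzene ring of the target (chromene numbering O1, C2–C4, C4a, C5–C8, C8a) is a fully substituted hydroquinone: the oxygens on C5 and C8 are para, the C7 methoxy group is the neighbour of C8, and the C4a–C8a edge belongs to the pyran ring as an aryl enol ether. That ring is therefore built in one operation from a dihydropyranyl(methoxy)carbene complex of chromium (C4a, C8a, C5), methoxyethyne (C6, C7) and one CO ligand (C8), which forms C5–C6, C7–C8 and C8–C8a and delivers a 4-methoxyphenol. C6 acylation, oxidation to the 5,8-quinone and a redox-neutral tautomerization then give the chromene hydroquinone.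

Key step: step 5

Remark on the chemistry: the target is achiral, so no stereocentre has to be set. Cr(CO)6 is numbered as a starting material because two of its carbons become C5 and C8 of the arene.

**Route**

Step 1
Reactants: 1 acrolein; 2 2-methylpropene
Product: 3 2,2-dimethyl-3,4-dihydro-2H-pyran
Conditions: neat (excess 2), hydroquinone (cat.), sealed autoclave, 190 °C
Reagents that add atoms: none
Why: Thermal inverse-electron-demand hetero-Diels–Alder reaction with acrolein as the 1-oxadiene, in which the CH2 terminus of 2-methylpropene bonds to the acrolein β-carbon and oxygen bonds to the carbon that best carries positive charge, so the gem-dimethyl group ends up next to oxygen.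

Step 2
Reactants: 3 2,2-dimethyl-3,4-dihydro-2H-pyran
Product: 5 5-bromo-2,2-dimethyl-3,4-dihydro-2H-pyran, via trans-dibromide 4 (not isolated)
Conditions: Br2, CH2Cl2, −78 °C; then Et3N, −78 °C → rt
Reagents that add atoms: bromine, BrBr
Why: Electrophilic bromination of the enol ether gives the 2,3-dibromide, and amine-induced dehydrobromination through the oxocarbenium ion removes the anomeric bromide and the proton on the bromine-bearing carbon, which leaves bromine on the β-carbon of the regenerated enol ether and erases both stereocentres of 4.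

Step 3
Reactants: 5 5-bromo-2,2-dimethyl-3,4-dihydro-2H-pyran; 6 hexacarbonylchromium
Product: 9 pentacarbonyl[(6,6-dimethyl-5,6-dihydro-4H-pyran-3-yl)(methoxy)methylidene]chromium, via vinyllithium 7 (not isolated), via lithium acylchromate 8 (not isolated)
Conditions: t-BuLi (2 equiv), Et2O, −78 °C; Cr(CO)6, Et2O, −78 °C → rt; Me3OBF4, CH2Cl2, 0 °C
Reagents that add atoms: trimethyloxonium tetrafluoroborate, C[O+](C)C.F[B-](F)(F)F
Why: Fischer carbene synthesis: bromine–lithium exchange gives a cyclic β-lithio enol ether that cannot β-eliminate within the six-membered ring, this adds to a CO ligand of Cr(CO)6, and the resulting acylchromate is O-methylated by the hard oxonium salt.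

Step 4
Reactants: 10 chloroacetaldehyde dimethyl acetal
Product: 12 methoxyethyne, via sodium methoxyacetylide 11 (not isolated)
Conditions: NaNH2 (3 equiv), liq. NH3, −33 °C; then cold aq. NH4Cl, −70 °C → rt, distilled into cold THF
Reagents that add atoms: none
Why: Twofold base-induced elimination (HCl, then methanol) from the chloroacetal, with the third equivalent of NaNH2 holding the volatile ynol ether as its sodium acetylide until protonation, which is the established preparation of 1-alkoxyalkynes.

Step 5
Reactants: 9 pentacarbonyl[(6,6-dimethyl-5,6-dihydro-4H-pyran-3-yl)(methoxy)methylidene]chromium; 12 methoxyethyne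
Product: 14 5,7-dimethoxy-2,2-dimethylchroman-8-ol, via tricarbonylchromium arene complex 13 (not isolated)
Conditions: 12 (2 equiv, slow addition), THF, 50 °C, Ar; then air, Et2O, daylight, rt
Reagents that add atoms: none
Why: Proposed new method: loss of one CO from 9 lets methoxyethyne bind and insert into the Cr=C bond with its CH terminus bonding to the former carbene carbon (C5–C6), which gives a chromium vinylcarbene whose new carbene carbon carries the methoxy group (C7), and CO insertion then makes C7–C8 in a metal-bound dienylketene. The one new ring, the benzene ring, closes by 6π-electrocyclization of that dienylketene, the ketene carbon C8 bonding to the enol-ether CH carbon C8a, and the cyclohexadienone so formed tautomerizes to the phenol, obtained first as its Cr(CO)3 complex 13 and freed by air. The closest known reaction type is the Dötz benzannulation of alkenyl(alkoxy)carbene complexes of chromium with terminal alkynes, together with the polar insertion of ynamines into such carbenes, which shows the same regiochemistry; a 1-alkoxyalkyne has not been shown as the alkyne partner. No stereocentre is formed. The step needs regioselective insertion, which the size difference (H against OMe, the larger group going next to the CO-derived carbon) and the nucleophilic CH terminus of the ynol ether both favour, and it needs CO insertion to outrun arrest at the methoxy-stabilized carbene, which THF, moderate heat and slow addition of the alkyne should favour.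

Step 6
Reactants: 14 5,7-dimethoxy-2,2-dimethylchroman-8-ol; 15 3-phenylpropanoic acid
Product: 16 1-(8-hydroxy-5,7-dimethoxy-2,2-dimethylchroman-6-yl)-3-phenylpropan-1-one
Conditions: BF3·OEt2 (neat), 65 °C, Ar; then aq. NaOAc
Reagents that add atoms: none
Why: Friedel–Crafts (Nencki-type) acylation by the BF3-activated carboxylic acid at C6, the only unsubstituted ring position, which is activated by the ortho methoxy groups on C5 and C7 and by the para ring oxygen O1 as in acylations of phloroglucinol ethers, while the saturated chroman ring tolerates the Lewis acid.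

Step 7
Reactants: 16 1-(8-hydroxy-5,7-dimethoxy-2,2-dimethylchroman-6-yl)-3-phenylpropan-1-one
Product: 17 7-methoxy-2,2-dimethyl-6-(3-phenylpropanoyl)chroman-5,8-dione
Conditions: (NH4)2Ce(NO3)6 (2.2 equiv), MeCN/H2O, 0 °C
Reagents that add atoms: water, O
Why: Two-electron oxidation of the 4-methoxyphenol by tetravalent cerium, in which water adds at C5 of the phenoxonium ion and methanol is expelled to give the para-quinone, while the C7 methoxy group is kept because the para-quinone is favoured over the ortho-quinone.

Step 8
Reactants: 17 7-methoxy-2,2-dimethyl-6-(3-phenylpropanoyl)chroman-5,8-dione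
Product: 19 flemistrictin D, 1-(5,8-dihydroxy-7-methoxy-2,2-dimethyl-2H-chromen-6-yl)-3-phenylpropan-1-one, via ortho-quinone methide 18 (not isolated)
Conditions: Et3N (20 mol %), degassed CH2Cl2, Ar, rt
Reagents that add atoms: none
Why: Base-mediated tautomerization of an alkylquinone to its ortho-quinone methide (proton loss from C4, vinylogous to the C8 carbonyl) followed by a second proton shift from C3 to O5, which aromatizes the ring to the hydroquinone and leaves the C3=C4 double bond; the isomerization is redox-neutral, is driven by aromatization and styrene-type conjugation, and uses a tertiary amine that cannot replace the C7 methoxy group.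

**Compound list**

1 | acrolein | C=CC=O | starting material
2 | 2-methylpropene | CC(C)=C | starting material
3 | 2,2-dimethyl-3,4-dihydro-2H-pyran | CC1(C)CCC=CO1 | intermediate
4 | trans-2,3-dibromo-6,6-dimethyltetrahydro-2H-pyran (racemic, one enantiomer drawn) | Br[C@H]1OC(C)(C)CC[C@@H]1Br | intermediate
5 | 5-bromo-2,2-dimethyl-3,4-dihydro-2H-pyran | CC1(C)CCC(Br)=CO1 | intermediate
6 | hexacarbonylchromium, Cr(CO)6 | O=C=[Cr](=C=O)(=C=O)(=C=O)(=C=O)=C=O | starting material
7 | (6,6-dimethyl-5,6-dihydro-4H-pyran-3-yl)lithium | [Li]C1=COC(C)(C)CC1 | intermediate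
8 | lithium pentacarbonyl[(6,6-dimethyl-5,6-dihydro-4H-pyran-3-yl)(oxido)methylidene]chromate | [Li+].[O-]C(=[Cr](=C=O)(=C=O)(=C=O)(=C=O)=C=O)C1=COC(C)(C)CC1 | intermediate
9 | pentacarbonyl[(6,6-dimethyl-5,6-dihydro-4H-pyran-3-yl)(methoxy)methylidene]chromium | COC(=[Cr](=C=O)(=C=O)(=C=O)(=C=O)=C=O)C1=COC(C)(C)CC1 | intermediate
10 | chloroacetaldehyde dimethyl acetal | COC(CCl)OC | starting material
11 | sodium methoxyacetylide | [Na+].[C-]#COC | intermediate
12 | methoxyethyne | COC#C | intermediate
13 | tricarbonyl(η6-5,7-dimethoxy-2,2-dimethylchroman-8-ol)chromium (arene and Cr(CO)3 written as two components) | COc1cc(OC)c2c(c1O)OC(C)(C)CC2.O=C=[Cr](=C=O)=C=O | intermediate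
14 | 5,7-dimethoxy-2,2-dimethylchroman-8-ol | COc1cc(OC)c2c(c1O)OC(C)(C)CC2 | intermediate
15 | 3-phenylpropanoic acid | OC(=O)CCc1ccccc1 | starting material
16 | 1-(8-hydroxy-5,7-dimethoxy-2,2-dimethylchroman-6-yl)-3-phenylpropan-1-one | COc1c(O)c2c(c(OC)c1C(=O)CCc1ccccc1)CCC(C)(C)O2 | intermediate
17 | 7-methoxy-2,2-dimethyl-6-(3-phenylpropanoyl)chroman-5,8-dione | COC1=C(C(=O)CCc2ccccc2)C(=O)C2=C(OC(C)(C)CC2)C1=O | intermediate
18 | 8-hydroxy-7-methoxy-2,2-dimethyl-6-(3-phenylpropanoyl)-2,3-dihydro-5H-chromen-5-one | COC1=C(C(=O)CCc2ccccc2)C(=O)C2=CCC(C)(C)OC2=C1O | intermediate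
19 | flemistrictin D, 1-(5,8-dihydroxy-7-methoxy-2,2-dimethyl-2H-chromen-6-yl)-3-phenylpropan-1-one | COc1c(O)c2c(c(O)c1C(=O)CCc1ccccc1)C=CC(C)(C)O2 | target

**Step count and risks**

Total step count: 8. Longest linear sequence: 7 steps (steps 1, 2, 3, 5, 6, 7, 8); step 4 is a one-step side branch.

Steps most likely to fail:

1. Step 5. The electron-rich alkyne may insert without subsequent CO insertion, so that the sequence stops at a methoxy-stabilized carbene stage, or it may oligomerize at chromium. Irradiation under CO would be tried first within the step. Fallback with known chemistry, setting out from 9 and returning at 14: the Dötz benzannulation is run with 2-ethynyl-4,4,5,5-tetramethyl-1,3,2-dioxaborolane (THF, 50 °C; then air), an alkynylboronate partner whose boryl group, as the larger alkyne substituent, is expected next to the new phenol, to give 5-methoxy-2,2-dimethyl-7-(4,4,5,5-tetramethyl-1,3,2-dioxaborolan-2-yl)chroman-8-ol F1. O-Benzylation (BnBr, K2CO3, DMF) should give 2-[8-(benzyloxy)-5-methoxy-2,2-dimethylchroman-7-yl]-4,4,5,5-tetramethyl-1,3,2-dioxaborolane F2. Oxidation of the C–B bond (NaBO3·4H2O, THF/H2O) should give 8-(benzyloxy)-5-methoxy-2,2-dimethylchroman-7-ol F3. Methylation (MeI, K2CO3, acetone) should give 8-(benzyloxy)-5,7-dimethoxy-2,2-dimethylchroman F4, and hydrogenolysis (H2, 10% Pd/C, EtOAc) rejoins the route at 14.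

2. Step 8. Proton loss may occur from the acyl side chain instead of C4 and lead towards a chalcone-type isomer, the quinone methide may dimerize before the second proton shift, the doubly activated C7 methoxy group may be displaced, or the product may re-oxidize in air. Fallback setting out from 16 and returning at 19, which introduces the double bond by dehydrogenation before the quinone stage: acetylation (Ac2O, pyridine) should give 5,7-dimethoxy-2,2-dimethyl-6-(3-phenylpropanoyl)chroman-8-yl acetate F5. Benzylic dehydrogenation (DDQ, dioxane, reflux) should give 5,7-dimethoxy-2,2-dimethyl-6-(3-phenylpropanoyl)-2H-chromen-8-yl acetate F6. Methanolysis (K2CO3, MeOH) should give 1-(8-hydroxy-5,7-dimethoxy-2,2-dimethyl-2H-chromen-6-yl)-3-phenylpropan-1-one F7. Oxidation ((NH4)2Ce(NO3)6, MeCN/H2O, 0 °C) should give 7-methoxy-2,2-dimethyl-6-(3-phenylpropanoyl)-2H-chromene-5,8-dione F8, and reduction (Na2S2O4, EtOAc/H2O) gives 19.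

3. Step 6. Acylation between two methoxy groups may be slow, and it competes with O-acylation of the C8 phenol, Lewis-acid demethylation beside the new ketone and oxidation of the electron-rich phenol. Fallback setting out from 14 (with 15) and returning at 16, which replaces electrophilic substitution by directed metalation: protection (MOMCl, i-Pr2NEt, CH2Cl2) should give 5,7-dimethoxy-8-(methoxymethoxy)-2,2-dimethylchroman F9. Acid 15 is converted (1,1'-carbonyldiimidazole; then MeNH(OMe)·HCl, CH2Cl2) into N-methoxy-N-methyl-3-phenylpropanamide F10. Lithiation of F9 at C6, the only aromatic C–H and flanked by two methoxy groups (n-BuLi, TMEDA, THF, 0 °C), and addition of F10 should give 1-[5,7-dimethoxy-8-(methoxymethoxy)-2,2-dimethylchroman-6-yl]-3-phenylpropan-1-one F11, and acetal cleavage (HCl, MeOH, 40 °C) rejoins the route at 16.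

Further compounds
F1 | step 5 | 5-methoxy-2,2-dimethyl-7-(4,4,5,5-tetramethyl-1,3,2-dioxaborolan-2-yl)chroman-8-ol | COc1cc(B2OC(C)(C)C(C)(C)O2)c(O)c2OC(C)(C)CCc12
F2 | step 5 | 2-[8-(benzyloxy)-5-methoxy-2,2-dimethylchroman-7-yl]-4,4,5,5-tetramethyl-1,3,2-dioxaborolane | COc1cc(B2OC(C)(C)C(C)(C)O2)c(OCc2ccccc2)c2OC(C)(C)CCc12
F3 | step 5 | 8-(benzyloxy)-5-methoxy-2,2-dimethylchroman-7-ol | COc1cc(O)c(OCc2ccccc2)c2OC(C)(C)CCc12
F4 | step 5 | 8-(benzyloxy)-5,7-dimethoxy-2,2-dimethylchroman | COc1cc(OC)c(OCc2ccccc2)c2OC(C)(C)CCc12
F5 | step 8 | 5,7-dimethoxy-2,2-dimethyl-6-(3-phenylpropanoyl)chroman-8-yl acetate | CC(=O)Oc1c(OC)c(C(=O)CCc2ccccc2)c(OC)c2CCC(C)(C)Oc12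
F6 | step 8 | 5,7-dimethoxy-2,2-dimethyl-6-(3-phenylpropanoyl)-2H-chromen-8-yl acetate | CC(=O)Oc1c(OC)c(C(=O)CCc2ccccc2)c(OC)c2C=CC(C)(C)Oc12
F7 | step 8 | 1-(8-hydroxy-5,7-dimethoxy-2,2-dimethyl-2H-chromen-6-yl)-3-phenylpropan-1-one | COc1c(O)c2OC(C)(C)C=Cc2c(OC)c1C(=O)CCc1ccccc1
F8 | step 8 | 7-methoxy-2,2-dimethyl-6-(3-phenylpropanoyl)-2H-chromene-5,8-dione | COC1=C(C(=O)CCc2ccccc2)C(=O)C2=C(OC(C)(C)C=C2)C1=O
F9 | step 6 | 5,7-dimethoxy-8-(methoxymethoxy)-2,2-dimethylchroman | COCOc1c(OC)cc(OC)c2CCC(C)(C)Oc12
F10 | step 6 | N-methoxy-N-methyl-3-phenylpropanamide | CON(C)C(=O)CCc1ccccc1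
F11 | step 6 | 1-[5,7-dimethoxy-8-(methoxymethoxy)-2,2-dimethylchroman-6-yl]-3-phenylpropan-1-one | COCOc1c(OC)c(C(=O)CCc2ccccc2)c(OC)c2CCC(C)(C)Oc12
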